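**Plan**

Rings: A = trimethylcyclohexene; B = dihydropyranone (O1, C2 to C6); C = butyrolactone (O1, C2, C3, C4, C5=O; C3 is bonded to C6 of ring B).
Retrosynthetic cuts, in this order: C4–C5 of ring C; C3=C4 of ring B (metathesis) and the ring-B ester C–O; the CH2–CH2 bond next to C3 of ring B (enolate alkylation); the bond between the (E)-alkene CH and its CH2 (alkenylalanate plus epoxide).
Enabling feature: C5 of ring C carries only O1 and the C4 methylene, and C3 carries one H. The array O1–C5(=O)–C4H2–C3H is therefore the adduct of an O-formyl C–H bond across a C3=C4 methylidene, and the precursor is simply the formate of a 2-substituted allyl alcohol.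
Forward order: side-chain acrylic acid from dihydro-β-ionone (ring A bought in); core allylic alcohol from 2-methylidenepropane-1,3-diol; esterification; ring B by metathesis; ring C last by formyl C–H addition, an isomerisation that loses no atom.
Stereochemistry: C6 of ring B from a Keck allylation with (R)-BINOL; C3 of ring C is set in the key step under control of C6; the (E)-alkene comes from syn-carboalumination; the ring-B alkene geometry is enforced by the ring.

Key step: step 14

Remark: the numbered starting materials and the reagents named in the steps are taken to be commercially available; compound 9 is a racemate at a centre that is removed in step 5.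

**Route**

Step 1
Reactants: 1 4-(2,6,6-trimethylcyclohex-1-en-1-yl)butan-2-one (dihydro-β-ionone)
Product: 3 2-(but-3-yn-1-yl)-1,3,3-trimethylcyclohex-1-ene, via enol phosphate 2 (not isolated)
Conditions: LiN(iPr)2, THF, −78 °C; ClP(O)(OEt)2, −78 °C to rt; LiN(iPr)2 (2.3 equiv), THF, −78 °C to rt; H2O
Reagents that add atoms: none
Why: Kinetic deprotonation on the CH3 side, O-phosphorylation and amide-induced elimination of diethyl phosphate from the terminal enol phosphate should give the terminal alkyne (methyl ketone to alkyne conversion), with no stereocentre formed and the tetrasubstituted ring alkene inert.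

Step 2
Reactants: 3 2-(but-3-yn-1-yl)-1,3,3-trimethylcyclohex-1-ene
Product: 6 (3E)-4-methyl-6-(2,6,6-trimethylcyclohex-1-en-1-yl)hex-3-en-1-ol, via alkenylalane 4 (not isolated), via lithium alanate 5 (not isolated)
Conditions: AlMe3 (2 equiv), Cp2ZrCl2 (0.25 equiv), CH2Cl2, 0 °C to rt; volatiles removed in vacuo; n-BuLi, hexane/THF, −78 °C; ethylene oxide, −78 °C to rt; H2O
Reagents that add atoms: trimethylaluminium, C[Al](C)C; ethylene oxide, C1CO1
Why: Zirconium-catalysed carboalumination (Negishi carboalumination) adds CH3 and Al syn with Al on the terminal carbon, and the derived alanate opens ethylene oxide with retention at the alkenyl carbon, so the (E)-trisubstituted alkene is fixed by the syn addition.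

Step 3
Reactants: 6 (3E)-4-methyl-6-(2,6,6-trimethylcyclohex-1-en-1-yl)hex-3-en-1-ol
Product: 7 2-[(3E)-6-iodo-3-methylhex-3-en-1-yl]-1,3,3-trimethylcyclohex-1-ene
Conditions: I2, PPh3, imidazole, CH2Cl2, 0 °C to rt
Reagents that add atoms: iodine, II
Why: Appel-type iodination replaces the primary hydroxyl by SN2 displacement of the oxyphosphonium ion and leaves both alkenes untouched.

Step 4
Reactants: 7 2-[(3E)-6-iodo-3-methylhex-3-en-1-yl]-1,3,3-trimethylcyclohex-1-ene; 8 triethyl phosphonoacetate (2 equiv)
Product: 9 ethyl (5E)-2-(diethoxyphosphoryl)-6-methyl-8-(2,6,6-trimethylcyclohex-1-en-1-yl)oct-5-enoate (racemic)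
Conditions: NaH, DMF, 0 °C; then 7, 60 °C
Reagents that add atoms: none
Why: The sodium salt of the phosphonoacetate, used in excess to hold back double alkylation, should displace the unhindered primary iodide (SN2 C-alkylation of a stabilised carbanion); the new α-centre is racemic and is destroyed in step 5.

Step 5
Reactants: 9 ethyl (5E)-2-(diethoxyphosphoryl)-6-methyl-8-(2,6,6-trimethylcyclohex-1-en-1-yl)oct-5-enoate
Product: 10 ethyl (5E)-6-methyl-2-methylidene-8-(2,6,6-trimethylcyclohex-1-en-1-yl)oct-5-enoate
Conditions: aq. HCHO (37 %), K2CO3, THF/H2O, rt to 50 °C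
Reagents that add atoms: formaldehyde, C=O
Why: Horner–Wadsworth–Emmons olefination with formaldehyde under mild carbonate conditions converts the α-alkyl phosphonoacetate into the 2-substituted acrylate, and a terminal methylidene has no geometry to control.

Step 6
Reactants: 10 ethyl (5E)-6-methyl-2-methylidene-8-(2,6,6-trimethylcyclohex-1-en-1-yl)oct-5-enoate
Product: 11 (5E)-6-methyl-2-methylidene-8-(2,6,6-trimethylcyclohex-1-en-1-yl)oct-5-enoic acid
Conditions: LiOH, THF/H2O, rt; then 1 M HCl to pH 3
Reagents that add atoms: lithium hydroxide, [Li+].[OH-]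
Why: Saponification, with hydroxide adding only slowly to an α-alkyl acrylate, followed by mild acidification should give the acrylic acid.

Step 7
Reactants: 12 2-methylidenepropane-1,3-diol
Product: 13 2-({[tert-butyl(dimethyl)silyl]oxy}methyl)prop-2-en-1-ol
Conditions: NaH (1.0 equiv), THF, 0 °C; TBSCl (1.0 equiv), 0 °C to rt
Reagents that add atoms: tert-butyl(chloro)dimethylsilane, CC(C)(C)[Si](C)(C)Cl
Why: One equivalent of NaH gives the sparingly soluble monoalkoxide of the symmetric diol, which is silylated once (monosilylation of a symmetric diol), leaving one allylic hydroxyl free.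

Step 8
Reactants: 13 2-({[tert-butyl(dimethyl)silyl]oxy}methyl)prop-2-en-1-ol
Product: 14 2-({[tert-butyl(dimethyl)silyl]oxy}methyl)prop-2-enal
Conditions: PhI(OAc)2, TEMPO (10 mol %), CH2Cl2, rt
Reagents that add atoms: none
Why: Nitroxyl-catalysed oxidation with a hypervalent iodine co-oxidant stops at the aldehyde for a primary allylic alcohol and tolerates the silyl ether.

Step 9
Reactants: 14 2-({[tert-butyl(dimethyl)silyl]oxy}methyl)prop-2-enal
Product: 15 (3R)-2-({[tert-butyl(dimethyl)silyl]oxy}methyl)hexa-1,5-dien-3-ol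
Conditions: Ti(OiPr)4 (10 mol %), (R)-BINOL (20 mol %), 4 Å MS, CH2Cl2; allylSnBu3, −20 °C; aq. NaHCO3
Reagents that add atoms: allyltributylstannane, C=CC[Sn](CCCC)(CCCC)CCCC
Why: Keck allylation: the chiral titanium BINOLate activates the aldehyde and the allylstannane adds 1,2 to one enantioface, and (R)-BINOL is expected to give the (3R) alcohol (the alkenyl substituent outranks allyl), which becomes C6 of ring B.

Step 10
Reactants: 15 (3R)-2-({[tert-butyl(dimethyl)silyl]oxy}methyl)hexa-1,5-dien-3-ol; 11 (5E)-6-methyl-2-methylidene-8-(2,6,6-trimethylcyclohex-1-en-1-yl)oct-5-enoic acid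
Product: 16 (3R)-2-({[tert-butyl(dimethyl)silyl]oxy}methyl)hexa-1,5-dien-3-yl (5E)-6-methyl-2-methylidene-8-(2,6,6-trimethylcyclohex-1-en-1-yl)oct-5-enoate
Conditions: DCC, DMAP (cat.), CH2Cl2, 0 °C to rt
Reagents that add atoms: none
Why: Steglich esterification joins the secondary alcohol and the acrylic acid under neutral conditions, with retention at the carbinol carbon because its C–O bond is not broken.

Step 11
Reactants: 16 (3R)-2-({[tert-butyl(dimethyl)silyl]oxy}methyl)hexa-1,5-dien-3-yl (5E)-6-methyl-2-methylidene-8-(2,6,6-trimethylcyclohex-1-en-1-yl)oct-5-enoate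
Product: 17 (6R)-6-(3-{[tert-butyl(dimethyl)silyl]oxy}prop-1-en-2-yl)-3-[(3E)-4-methyl-6-(2,6,6-trimethylcyclohex-1-en-1-yl)hex-3-en-1-yl]-5,6-dihydro-2H-pyran-2-one
Conditions: second-generation Grubbs catalyst (5 mol %), toluene (0.005 M), 80 °C
Reagents that add atoms: none
Why: Ring-closing metathesis: the ruthenium carbene should load at the only monosubstituted alkene and close onto the acrylate methylidene to give six-membered ring B, whereas the allylic methylidene could only close a four-membered ring and the tri- and tetrasubstituted side-chain alkenes are too hindered.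

Step 12
Reactants: 17 (6R)-6-(3-{[tert-butyl(dimethyl)silyl]oxy}prop-1-en-2-yl)-3-[(3E)-4-methyl-6-(2,6,6-trimethylcyclohex-1-en-1-yl)hex-3-en-1-yl]-5,6-dihydro-2H-pyran-2-one
Product: 18 (6R)-6-(3-hydroxyprop-1-en-2-yl)-3-[(3E)-4-methyl-6-(2,6,6-trimethylcyclohex-1-en-1-yl)hex-3-en-1-yl]-5,6-dihydro-2H-pyran-2-one
Conditions: HF·pyridine, pyridine, THF, 0 °C to rt
Reagents that add atoms: none
Why: Buffered HF·pyridine cleaves the primary allylic silyl ether (fluoride-driven Si–O cleavage) without opening the lactone or protonating the trisubstituted alkenes.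

Step 13
Reactants: 18 (6R)-6-(3-hydroxyprop-1-en-2-yl)-3-[(3E)-4-methyl-6-(2,6,6-trimethylcyclohex-1-en-1-yl)hex-3-en-1-yl]-5,6-dihydro-2H-pyran-2-one
Product: 19 2-[(2R)-5-[(3E)-4-methyl-6-(2,6,6-trimethylcyclohex-1-en-1-yl)hex-3-en-1-yl]-6-oxo-3,6-dihydro-2H-pyran-2-yl]prop-2-en-1-yl formate
Conditions: HCO2H, DCC, DMAP (cat.), CH2Cl2, 0 °C
Reagents that add atoms: formic acid, OC=O
Why: Carbodiimide-mediated formylation of the primary alcohol (Steglich-type esterification) gives the allyl formate under neutral conditions that leave the unsaturated lactone untouched.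

Step 14
Reactants: 19 2-[(2R)-5-[(3E)-4-methyl-6-(2,6,6-trimethylcyclohex-1-en-1-yl)hex-3-en-1-yl]-6-oxo-3,6-dihydro-2H-pyran-2-yl]prop-2-en-1-yl formate
Product: 20 (6R)-3-[(3E)-4-methyl-6-(2,6,6-trimethylcyclohex-1-en-1-yl)hex-3-en-1-yl]-6-[(3R)-5-oxooxolan-3-yl]-5,6-dihydro-2H-pyran-2-one (CNP0207009.2)
Conditions: Ru3(CO)12 (5 mol %), Bu4NI (15 mol %), toluene, 135 °C, sealed tube, argon
Reagents that add atoms: none
Why: Proposed new method: the formyl C–H bond of 19 should add oxidatively to iodide-ligated zerovalent ruthenium to give an (alkoxycarbonyl)ruthenium hydride, the tethered 1,1-disubstituted alkene then inserts into Ru–H with H going to the substituted carbon and Ru to the CH2 terminus, and C–C reductive elimination from the six-membered oxaruthenacycle forms the C4–C5 bond of ring C with no by-product. The closest known reaction types are the Ru3(CO)12/halide-catalysed cyclisation of N-allylformamides to pyrrolidin-2-ones, the ruthenium-catalysed hydroesterification of alkenes with formate esters and the rhodium-catalysed hydroacylation of 4-substituted pent-4-enals to cyclopentanones, of which 19 is the 2-oxa analogue. Ring C closes in a formally 5-endo-trig sense at the alkene, which is accessible here because the bond arises by reductive elimination from a metallacycle and not by direct attack on the π bond. The new stereocentre C3 of ring C is set in the hydride insertion by 1,2-induction from C6 of ring B: with the C6–O bond anti to ruthenium and the C6–H turned towards the tether carbon, hydrogen should enter the alkene face that gives (3R), the anti relation of the ring-B oxygen and the OCH2 branch, although this sense of induction is an expectation and not a secured outcome. The step needs regioselectivity, secured by ring size because the reverse insertion could only lead to a β-lactone, and chemoselectivity over the tri- and tetrasubstituted alkenes and the enoate, secured by the three-atom tether that lets only the allylic methylidene reach the Ru–H bond. If the formate loses CO first, the sealed tube keeps CO, alcohol 18 and the ruthenium hydride together, and hydroesterification of the same alkene should converge on 20.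

**Compound list**

1 | 4-(2,6,6-trimethylcyclohex-1-en-1-yl)butan-2-one (dihydro-β-ionone) | CC(=O)CCC1=C(C)CCCC1(C)C | starting material
2 | diethyl 4-(2,6,6-trimethylcyclohex-1-en-1-yl)but-1-en-2-yl phosphate (enol phosphate, formed in the flask) | C=C(CCC1=C(C)CCCC1(C)C)OP(=O)(OCC)OCC | intermediate
3 | 2-(but-3-yn-1-yl)-1,3,3-trimethylcyclohex-1-ene | C#CCCC1=C(C)CCCC1(C)C | intermediate
4 | dimethyl[(1E)-2-methyl-4-(2,6,6-trimethylcyclohex-1-en-1-yl)but-1-en-1-yl]alumane (alkenylalane, formed in the flask) | C[Al](C)/C=C(\C)CCC1=C(C)CCCC1(C)C | intermediate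
5 | lithium butyl(dimethyl)[(1E)-2-methyl-4-(2,6,6-trimethylcyclohex-1-en-1-yl)but-1-en-1-yl]aluminate (formed in the flask) | [Li+].CCCC[Al-](C)(C)/C=C(\C)CCC1=C(C)CCCC1(C)C | intermediate
6 | (3E)-4-methyl-6-(2,6,6-trimethylcyclohex-1-en-1-yl)hex-3-en-1-ol | OCC/C=C(\C)CCC1=C(C)CCCC1(C)C | intermediate
7 | 2-[(3E)-6-iodo-3-methylhex-3-en-1-yl]-1,3,3-trimethylcyclohex-1-ene | ICC/C=C(\C)CCC1=C(C)CCCC1(C)C | intermediate
8 | triethyl phosphonoacetate | CCOC(=O)CP(=O)(OCC)OCC | starting material
9 | ethyl (5E)-2-(diethoxyphosphoryl)-6-methyl-8-(2,6,6-trimethylcyclohex-1-en-1-yl)oct-5-enoate (racemic) | CCOC(=O)C(CC/C=C(\C)CCC1=C(C)CCCC1(C)C)P(=O)(OCC)OCC | intermediate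
10 | ethyl (5E)-6-methyl-2-methylidene-8-(2,6,6-trimethylcyclohex-1-en-1-yl)oct-5-enoate | CCOC(=O)C(=C)CC/C=C(\C)CCC1=C(C)CCCC1(C)C | intermediate
11 | (5E)-6-methyl-2-methylidene-8-(2,6,6-trimethylcyclohex-1-en-1-yl)oct-5-enoic acid | OC(=O)C(=C)CC/C=C(\C)CCC1=C(C)CCCC1(C)C | intermediate
12 | 2-methylidenepropane-1,3-diol | C=C(CO)CO | starting material
13 | 2-({[tert-butyl(dimethyl)silyl]oxy}methyl)prop-2-en-1-ol | C=C(CO)CO[Si](C)(C)C(C)(C)C | intermediate
14 | 2-({[tert-butyl(dimethyl)silyl]oxy}methyl)prop-2-enal | C=C(C=O)CO[Si](C)(C)C(C)(C)C | intermediate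
15 | (3R)-2-({[tert-butyl(dimethyl)silyl]oxy}methyl)hexa-1,5-dien-3-ol | C=CC[C@@H](O)C(=C)CO[Si](C)(C)C(C)(C)C | intermediate
16 | (3R)-2-({[tert-butyl(dimethyl)silyl]oxy}methyl)hexa-1,5-dien-3-yl (5E)-6-methyl-2-methylidene-8-(2,6,6-trimethylcyclohex-1-en-1-yl)oct-5-enoate | C=CC[C@@H](OC(=O)C(=C)CC/C=C(\C)CCC1=C(C)CCCC1(C)C)C(=C)CO[Si](C)(C)C(C)(C)C | intermediate
17 | (6R)-6-(3-{[tert-butyl(dimethyl)silyl]oxy}prop-1-en-2-yl)-3-[(3E)-4-methyl-6-(2,6,6-trimethylcyclohex-1-en-1-yl)hex-3-en-1-yl]-5,6-dihydro-2H-pyran-2-one | C=C(CO[Si](C)(C)C(C)(C)C)[C@H]1CC=C(CC/C=C(\C)CCC2=C(C)CCCC2(C)C)C(=O)O1 | intermediate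
18 | (6R)-6-(3-hydroxyprop-1-en-2-yl)-3-[(3E)-4-methyl-6-(2,6,6-trimethylcyclohex-1-en-1-yl)hex-3-en-1-yl]-5,6-dihydro-2H-pyran-2-one | C=C(CO)[C@H]1CC=C(CC/C=C(\C)CCC2=C(C)CCCC2(C)C)C(=O)O1 | intermediate
19 | 2-[(2R)-5-[(3E)-4-methyl-6-(2,6,6-trimethylcyclohex-1-en-1-yl)hex-3-en-1-yl]-6-oxo-3,6-dihydro-2H-pyran-2-yl]prop-2-en-1-yl formate | C=C(COC=O)[C@H]1CC=C(CC/C=C(\C)CCC2=C(C)CCCC2(C)C)C(=O)O1 | intermediate
20 | (6R)-3-[(3E)-4-methyl-6-(2,6,6-trimethylcyclohex-1-en-1-yl)hex-3-en-1-yl]-6-[(3R)-5-oxooxolan-3-yl]-5,6-dihydro-2H-pyran-2-one | CC1=C(CC/C(C)=C/CCC2=CC[C@H]([C@H]3COC(=O)C3)OC2=O)C(C)(C)CCC1 | target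

**Step count and risks**

Total steps: 14. Longest linear sequence: 11 steps (steps 1 to 6, then 10 to 14).

Steps most likely to fail:

Step 14 (proposed new method). The formyl C–H addition may be outrun by loss of CO from the formate, by ionisation of one of the two allylic C–O bonds at ruthenium or by migration of the methylidene double bond, and hydride may be delivered to the wrong alkene face. Fallback with known chemistry, setting out from 18 and coming back at 20: rhodium-catalysed hydroformylation of the 1,1-disubstituted allylic alcohol (Rh(acac)(CO)2, a chiral phosphine–phosphoramidite ligand chosen for the (3R) centre, CO/H2 1:1, toluene, 60 °C) should place the formyl group on the CH2 terminus. The aldehyde then closes onto the neighbouring hydroxyl to give (6R)-6-[(3R)-5-hydroxyoxolan-3-yl]-3-[(3E)-4-methyl-6-(2,6,6-trimethylcyclohex-1-en-1-yl)hex-3-en-1-yl]-5,6-dihydro-2H-pyran-2-one F1 as a mixture of anomers. Oxidation of the lactol with TEMPO (cat.) and PhI(OAc)2 in CH2Cl2 then gives 20. Here the configuration at C3 of ring C rests on the ligand and not on the substrate.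

Step 11. Ring closure may stall because the α-branched acrylate is a poor partner for the loaded ruthenium carbene, so that intermolecular metathesis of the terminal alkene takes over. Fallback, setting out from 15 and 7 and coming back at 17 (it bypasses steps 4 to 6 and 10): acylation of 15 with acryloyl chloride and Et3N gives (3R)-2-({[tert-butyl(dimethyl)silyl]oxy}methyl)hexa-1,5-dien-3-yl prop-2-enoate F2. Its ring-closing metathesis with the second-generation Grubbs catalyst, a closure that is routine for unsubstituted acrylates, gives (6R)-6-(3-{[tert-butyl(dimethyl)silyl]oxy}prop-1-en-2-yl)-5,6-dihydro-2H-pyran-2-one F3. α-Iodination with I2 and pyridine in CH2Cl2 gives (6R)-6-(3-{[tert-butyl(dimethyl)silyl]oxy}prop-1-en-2-yl)-3-iodo-5,6-dihydro-2H-pyran-2-one F4. Zinc insertion into 7 (Zn dust, LiCl, THF, 40 °C) gives iodo[(3E)-4-methyl-6-(2,6,6-trimethylcyclohex-1-en-1-yl)hex-3-en-1-yl]zinc F5, and Negishi coupling of F4 with F5 (PdCl2(dppf), THF, rt) attaches the side chain at C3 of ring B to give 17.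

Step 9. Enantioface discrimination may be insufficient, or turnover slow, with the α-branched enal under chiral Lewis acid catalysis. Fallback, setting out from 14 and coming back at 15: stoichiometric reagent control through the closed chair transition state of a chiral allylborane (Brown allylation with (+)-B-allyldiisopinocampheylborane, Et2O, −78 °C, then NaOH/H2O2). This gives 15 directly and makes no compound outside the list (F0).

**Further compounds**

F1 | step 14 | (6R)-6-[(3R)-5-hydroxyoxolan-3-yl]-3-[(3E)-4-methyl-6-(2,6,6-trimethylcyclohex-1-en-1-yl)hex-3-en-1-yl]-5,6-dihydro-2H-pyran-2-one | CC1=C(CC/C(C)=C/CCC2=CC[C@H]([C@H]3COC(O)C3)OC2=O)C(C)(C)CCC1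
F2 | step 11 | (3R)-2-({[tert-butyl(dimethyl)silyl]oxy}methyl)hexa-1,5-dien-3-yl prop-2-enoate | C=CC[C@@H](OC(=O)C=C)C(=C)CO[Si](C)(C)C(C)(C)C
F3 | step 11 | (6R)-6-(3-{[tert-butyl(dimethyl)silyl]oxy}prop-1-en-2-yl)-5,6-dihydro-2H-pyran-2-one | C=C(CO[Si](C)(C)C(C)(C)C)[C@H]1CC=CC(=O)O1
F4 | step 11 | (6R)-6-(3-{[tert-butyl(dimethyl)silyl]oxy}prop-1-en-2-yl)-3-iodo-5,6-dihydro-2H-pyran-2-one | C=C(CO[Si](C)(C)C(C)(C)C)[C@H]1CC=C(I)C(=O)O1
F5 | step 11 | iodo[(3E)-4-methyl-6-(2,6,6-trimethylcyclohex-1-en-1-yl)hex-3-en-1-yl]zinc | I[Zn]CC/C=C(\C)CCC1=C(C)CCCC1(C)C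
F0 | step 9 | none | none
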